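## The problem

The target is a germacranolide, (3R,6R,7R,8R,10R) in the usual numbering. It is a cyclodeca-1,4-diene (1E,4Z) whose C6–C7 bond is shared with a trans-fused α-methylene-γ-butyrolactone (C11=C13H2, C12 carbonyl, ring oxygen on C6). C8 carries an angelate, C3 a secondary hydroxyl and C10 a tertiary hydroxyl.

Of the five stereocentres, C10 is a quaternary carbinol that no neighbour can direct, so it is best taken from the chiral pool. C6, C7 and C8 are contiguous (6,7-syn and 6,8-anti in the extended chain), so C6 and C7 can be set together and C6 can then direct C8. C3 is insulated from the others by the E-alkene and needs reagent control.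

The ten-membered ring must be closed to a strained diene whose trisubstituted C4=C5 alkene is Z, which an unassisted ring closure does not guarantee. Several groups are fragile: the angelate isomerises to the tiglate with nucleophiles, base or heat; the α-methylene lactone is a Michael acceptor; the doubly allylic C3 carbinol ionises and oxidises easily; the diene is open to acid-induced transannular reactions.

The enabling feature is that O3 and O6 lie on the same face of the C3–C4=C5–C6 unit, a cis-but-2-ene-1,4-diol pattern. One silicon atom can therefore tie them into a seven-membered 1,3-dioxa-2-silacyclohept-5-ene that contains C4=C5 and can hold only the Z-alkene.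

## Retrosynthesis

**Lactone and C12 oxidation level.** The C12–O6 lactone bond is cut last, together with both Si–O bonds and the C10 silyl ether: acid 33 is desilylated to seco acid 34, which closes to 35. Oxidising a free tetraol at the end would expose the doubly allylic C3–OH, so C12 is carried as a PMB ether as far as 30 and oxidised in stages (31, 32, 33) while the silylene still covers O3 and O6. A C12 ester cannot be carried from the start, because the ketone stage (18) would then slip into conjugation. The forward step only asks a γ-hydroxy acid to lactonise.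

**C4=C5 (key cut).** In 30 the C4=C5 bond is cut by retro-metathesis to 29, in which O3 and O6 are already joined by a diisopropylsilylene and C3 and C6 carry isopropenyl and vinyl groups. Cuts at C1=C2 or C2–C3 would leave the Z-alkene to be made separately; here it is enforced by the seven-membered silacycle. Precursor 29 has no carbocycle, and all five stereocentres are set in open chain. The forward step asks the catalyst to start at the vinyl group, close on the isopropenyl group and ignore three other alkenes.

**Si–O bonds.** Cutting both Si–O bonds of 29 gives the acyclic 3,6-diol 27. The C10 oxygen stays silylated so that it cannot compete for silicon. Diol 27 comes from 25 by removing the O6 acetate (26) and then the secondary C3 silyl ether. The forward step is an eleven-membered ring closure by Si–O bond formation and needs dilution.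

**Angelate C–O bond.** 25 is cut to alcohol 22 and acid 23. The cut is placed here because 22 is the one intermediate in which O8 alone is free (O6 acetate, O3 and O10 silyl ethers). The esterification must not isomerise the Z-enoate.

**C8–H bond.** 22 is cut to β-hydroxy ketone 21 by a hydroxyl-directed Tishchenko reduction. It sets C8 from C6 (1,3-anti) and at once distinguishes O6 (acetate) from O8 (free). A plain directed reduction to the diol would leave two similar secondary alcohols.

**C6–C7 bond.** 21 is cut by a syn-aldol disconnection to ketone 18 and aldehyde 19. C8 comes from the chiral-pool fragment as an electrophilic carbon, so C7 must be the nucleophile. Placing the carbonyl at C8 makes C7 the more acidic α-position and lets C8 be set afterwards. The forward reaction must enolise towards C7, give the Z-enolate and choose the aldehyde face under reagent control.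

**C7–C8 bond.** 18 is cut, via alcohol 17, to aldehyde 12 and allylic bromide 15. The C8 stereochemistry of 17 is irrelevant because it is oxidised. 15 comes from 13 and 14 by a single etherification.

**C2–C3 bond.** 12 comes from ester 11, and this from allylic alcohol 10, which is cut at C2–C3 to alkyne 6 and aldehyde 7. Hydrometalation of 6 followed by catalytic asymmetric alkenylzinc addition sets the E-C1=C2 alkene and C3 in one step. This is done on the small fragment, before other alkenes are present.

**Chiral pool.** 6 comes from aldehyde 5 by one-carbon homologation (C2), and 5 comes from 1 through 2, 3 and 4. Acid 1 supplies C8, C9, C10, C14 and C1 with C10 already R. The two carboxyl groups are told apart by the neighbouring hydroxyl.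

## Roads not taken

**Alternative 1: nitrile oxide cycloaddition.** The cut is at C8–C9 and O–C10. In the open-chain aldoxime A1, a nitrile oxide generated at C8 adds to the 1,1-disubstituted end of the diene and closes the ring as the isoxazoline-bridged lactone A2.
- Merits: a C–C bond closes the ring, the lactone is carried intact, and the isoxazoline masks the C8/C10 oxygen pattern.
- Weak points: C10, a quaternary centre, is created in the macrocyclisation with no clear control element. The N–O bond must later be cleaved reductively beside an α-methylene lactone and two alkenes. The resulting C8 ketone must still be reduced to the 8R alcohol and acylated. The Z-C4=C5 alkene has to be built beforehand by other means.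
- Comparison: it is better than the chosen plan in needing no late oxidation-state changes at C12. Against this the chosen plan sets all five stereocentres acyclically with known control before ring closure.

**Alternative 2: carbonylative Stille macrocyclisation.** The cuts are C2–C3 and C3–C4. In A3, zerovalent palladium inserts into the Z-alkenyl iodide, takes up carbon monoxide and couples with the E-alkenylstannane to give the cross-conjugated dienone A4.
- Merits: highly convergent; both alkene geometries are fixed in the coupling partners; lactone and angelate are already in place, so the endgame is a single reduction.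
- Weak points: A4 holds three Michael acceptors in a strained ring. The Z-enone can isomerise. Direct coupling without CO would give a nine-membered ring. C3 must be set last by a 1,2-reduction whose facial selectivity rests only on an unknown macrocycle conformation.
- Comparison: on step count after the fragments this road is as good or better. The chosen plan sets against it a C3 centre fixed by a catalyst in open chain and a Z-alkene that never passes through an isomerisable enone.

**Alternative 3: Grob fragmentation.** The cut is the C1–C6 bond of the trans-decalin A5. An alkoxide at C6 expels an equatorial C2 mesylate and opens the bicycle to the cyclodecadienone A6.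
- Merits: this is the best-precedented way to a ten-membered ring. There is no entropic penalty, E-C1=C2 follows from the antiperiplanar arrangement, and Z-C4=C5 is inherited from a cyclohexene.
- Weak points: A5 needs seven stereocentres, three of which (C1, C2, C6) are destroyed. After fragmentation the C6 ketone must be reduced with the right facial selectivity next to an epimerisable C7 and a β-alkoxy group. A long exchange of protecting groups and oxidation to the lactone follows.
- Comparison: for the ring-forming event this road has clearly stronger precedent than the chosen one. The chosen plan sets against it a much shorter, acyclic route to its precursor and no stereocentres built only to be erased.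

Key step: step 18

Assumption: the facial senses quoted for (+)-MIB and for Ipc2BOTf from (+)-α-pinene follow the accepted transition-state models; both reagents exist as either enantiomer, so a reversed sense changes the reagent enantiomer and not the route.

Locants C1–C15 are those of the target; CIP descriptors quoted with them refer to the compound named.

## Route

Step 1
Reactants: 1 (R)-citramalic acid
Product: 2 dimethyl (2R)-2-hydroxy-2-methylbutanedioate
Conditions: MeOH, conc. H2SO4 (cat.), reflux
Reagents that add atoms: methanol, CO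
Why: Fischer esterification; the tertiary alcohol and the stereocentre are not touched.

Step 2
Reactants: 2 dimethyl (2R)-2-hydroxy-2-methylbutanedioate
Product: 3 methyl (3R)-3,4-dihydroxy-3-methylbutanoate
Conditions: BH3·SMe2, NaBH4 (5 mol%), THF, 0 °C to rt; MeOH quench
Reagents that add atoms: none
Why: Hydroxyl-directed borane reduction: boron bound to the tertiary alkoxide reduces only the neighbouring ester through a five-membered chelate, so the distal ester (C8) survives.

Step 3
Reactants: 3 methyl (3R)-3,4-dihydroxy-3-methylbutanoate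
Product: 4 methyl (3R)-3-methyl-3,4-bis(triethylsilyloxy)butanoate
Conditions: Et3SiOTf, 2,6-lutidine, CH2Cl2, −78 to 0 °C
Reagents that add atoms: triethylsilyl trifluoromethanesulfonate, CC[Si](CC)(CC)OS(=O)(=O)C(F)(F)F
Why: Silylation with the triflate is reactive enough for the tertiary alcohol; protecting both hydroxyls at once also prevents lactonisation onto the ester.

Step 4
Reactants: 4 methyl (3R)-3-methyl-3,4-bis(triethylsilyloxy)butanoate
Product: 5 methyl (3R)-3-methyl-4-oxo-3-(triethylsilyloxy)butanoate
Conditions: (COCl)2, DMSO, CH2Cl2, −78 to −30 °C; Et3N, −78 °C to rt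
Reagents that add atoms: none
Why: Swern oxidation: primary triethylsilyl ethers are cleaved and oxidised directly under these conditions while the tertiary silyl ether is inert; the aldehyde has no α-hydrogen and cannot epimerise.

Step 5
Reactants: 5 methyl (3R)-3-methyl-4-oxo-3-(triethylsilyloxy)butanoate
Product: 6 methyl (3R)-3-methyl-3-(triethylsilyloxy)pent-4-ynoate
Conditions: dimethyl (1-diazo-2-oxopropyl)phosphonate, K2CO3, MeOH, 0 °C to rt
Reagents that add atoms: dimethyl (1-diazo-2-oxopropyl)phosphonate, CC(=O)C(=[N+]=[N-])P(=O)(OC)OC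
Why: Ohira–Bestmann homologation adds C2 as the alkyne terminus under mild base; the methyl ester is unchanged in methanol.

Step 6
Reactants: 6 methyl (3R)-3-methyl-3-(triethylsilyloxy)pent-4-ynoate, 7 methacrolein
Product: 10 methyl (3R,4E,6R)-6-hydroxy-3,7-dimethyl-3-(triethylsilyloxy)octa-4,7-dienoate, via alkenyldicyclohexylborane 8 (not isolated), via alkenylmethylzinc 9 (not isolated)
Conditions: Cy2BH (from BH3·SMe2 and cyclohexene), toluene, 0 °C to rt; Me2Zn, −78 °C; (+)-MIB (5 mol%); 7, −78 to −10 °C
Reagents that add atoms: none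
Why: Hydroboration of the terminal alkyne is cis and anti-Markovnikov, and boron-to-zinc exchange keeps the E geometry. The amino-alcohol–zinc catalyst delivers the alkenyl group to the Re face of 7 (catalytic asymmetric alkenylzinc addition), which sets C3 as R. Ester and silyl ether tolerate borane and organozinc reagents.

Step 7
Reactants: 10 methyl (3R,4E,6R)-6-hydroxy-3,7-dimethyl-3-(triethylsilyloxy)octa-4,7-dienoate
Product: 11 methyl (3R,4E,6R)-3,7-dimethyl-3,6-bis(triethylsilyloxy)octa-4,7-dienoate
Conditions: Et3SiCl, imidazole, DMF, 0 °C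
Reagents that add atoms: chlorotriethylsilane, CC[Si](Cl)(CC)CC
Why: Standard silylation; the secondary silyl ether at C3 survives hydride, zinc, boron and samarium reagents and can later be removed in the presence of the tertiary one.

Step 8
Reactants: 11 methyl (3R,4E,6R)-3,7-dimethyl-3,6-bis(triethylsilyloxy)octa-4,7-dienoate
Product: 12 (3R,4E,6R)-3,7-dimethyl-3,6-bis(triethylsilyloxy)octa-4,7-dienal
Conditions: iBu2AlH, CH2Cl2, −78 °C; Rochelle salt work-up
Reagents that add atoms: none
Why: Partial ester reduction: the tetrahedral aluminium acetal, stabilised by the β-silyloxy group, collapses to the aldehyde only on work-up.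

Step 9
Reactants: 13 3-bromo-2-(bromomethyl)prop-1-ene, 14 4-methoxybenzyl alcohol
Product: 15 1-({[2-(bromomethyl)prop-2-en-1-yl]oxy}methyl)-4-methoxybenzene
Conditions: NaH, THF/DMF, 0 °C to rt (13 in threefold excess)
Reagents that add atoms: none
Why: Williamson ether synthesis; the excess of dibromide favours monoalkylation.

Step 10
Reactants: 12 (3R,4E,6R)-3,7-dimethyl-3,6-bis(triethylsilyloxy)octa-4,7-dienal, 15 1-({[2-(bromomethyl)prop-2-en-1-yl]oxy}methyl)-4-methoxybenzene
Product: 17 (4RS,6R,7E,9R)-1-(4-methoxybenzyloxy)-6,10-dimethyl-2-methylidene-6,9-bis(triethylsilyloxy)undeca-7,10-dien-4-ol, via allylzinc bromide 16 (not isolated)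
Conditions: Zn dust, THF, 0 °C to rt (Barbier mode); aq. NH4Cl work-up
Reagents that add atoms: none
Why: Zinc Barbier allylation forms C7–C8 under neutral conditions; the C8 epimer mixture does not matter because C8 is oxidised next.

Step 11
Reactants: 17 (4RS,6R,7E,9R)-1-(4-methoxybenzyloxy)-6,10-dimethyl-2-methylidene-6,9-bis(triethylsilyloxy)undeca-7,10-dien-4-ol
Product: 18 (6R,7E,9R)-1-(4-methoxybenzyloxy)-6,10-dimethyl-2-methylidene-6,9-bis(triethylsilyloxy)undeca-7,10-dien-4-one
Conditions: Dess–Martin periodinane, NaHCO3, CH2Cl2, 0 °C to rt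
Reagents that add atoms: none
Why: Dess–Martin oxidation; the buffer keeps the β,γ-alkene out of conjugation, and the silylated C10 oxygen cannot trigger a retro-aldol cleavage.

Step 12
Reactants: 18 (6R,7E,9R)-1-(4-methoxybenzyloxy)-6,10-dimethyl-2-methylidene-6,9-bis(triethylsilyloxy)undeca-7,10-dien-4-one, 19 acrolein
Product: 21 (3R,4S,7R,8E,10R)-3-hydroxy-4-[3-(4-methoxybenzyloxy)prop-1-en-2-yl]-7,11-dimethyl-7,10-bis(triethylsilyloxy)dodeca-1,8,11-trien-5-one, via Z-enolborinate 20 (not isolated)
Conditions: (−)-Ipc2BOTf [from (+)-α-pinene], iPr2NEt, CH2Cl2, −78 °C; 19, −78 to −20 °C; H2O2, pH 7 buffer, MeOH, 0 °C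
Reagents that add atoms: none
Why: Boron-mediated syn aldol: the bulky boron triflate enolises 18 on the more acidic, less hindered C7 side to the Z-enolborinate 20, whose chair transition state gives the 6,7-syn adduct. The isopinocampheyl ligands select the Si face of 19, which sets C6 as R and C7 with it.

Step 13
Reactants: 21 (3R,4S,7R,8E,10R)-3-hydroxy-4-[3-(4-methoxybenzyloxy)prop-1-en-2-yl]-7,11-dimethyl-7,10-bis(triethylsilyloxy)dodeca-1,8,11-trien-5-one
Product: 22 (3R,4R,5R,7R,8E,10R)-5-hydroxy-4-[3-(4-methoxybenzyloxy)prop-1-en-2-yl]-7,11-dimethyl-7,10-bis(triethylsilyloxy)dodeca-1,8,11-trien-3-yl acetate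
Conditions: SmI2 (0.3 equiv), MeCHO (6 equiv), THF, −10 °C
Reagents that add atoms: acetaldehyde, CC=O
Why: Evans–Tishchenko reduction: the samarium-bound hemiacetal of O6 with acetaldehyde delivers hydride intramolecularly to C8 through a chair-like transition state. This gives the 6,8-anti product (8R), with O6 as its acetate and O8 free.

Step 14
Reactants: 22 (3R,4R,5R,7R,8E,10R)-5-hydroxy-4-[3-(4-methoxybenzyloxy)prop-1-en-2-yl]-7,11-dimethyl-7,10-bis(triethylsilyloxy)dodeca-1,8,11-trien-3-yl acetate, 23 angelic acid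
Product: 25 (3R,4R,5R,7R,8E,10R)-3-acetoxy-4-[3-(4-methoxybenzyloxy)prop-1-en-2-yl]-7,11-dimethyl-7,10-bis(triethylsilyloxy)dodeca-1,8,11-trien-5-yl (2Z)-2-methylbut-2-enoate, via mixed anhydride 24 (not isolated)
Conditions: 23, 2,4,6-Cl3C6H2COCl, Et3N, toluene, rt; then 22, 75 °C
Reagents that add atoms: none
Why: Yamaguchi esterification: the hindered C8 alcohol attacks the angeloyl carbonyl of mixed anhydride 24. Omitting a nucleophilic catalyst avoids Z-to-E isomerisation to the tiglate.

Step 15
Reactants: 25 (3R,4R,5R,7R,8E,10R)-3-acetoxy-4-[3-(4-methoxybenzyloxy)prop-1-en-2-yl]-7,11-dimethyl-7,10-bis(triethylsilyloxy)dodeca-1,8,11-trien-5-yl (2Z)-2-methylbut-2-enoate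
Product: 26 (3R,4S,5R,7R,8E,10R)-3-hydroxy-4-[3-(4-methoxybenzyloxy)prop-1-en-2-yl]-7,11-dimethyl-7,10-bis(triethylsilyloxy)dodeca-1,8,11-trien-5-yl (2Z)-2-methylbut-2-enoate
Conditions: K2CO3, MeOH, 0 °C
Reagents that add atoms: none
Why: Transesterification: methoxide should remove the unhindered allylic acetate much faster than the α-branched, conjugated angelate; silyl and PMB ethers are stable.

Step 16
Reactants: 26 (3R,4S,5R,7R,8E,10R)-3-hydroxy-4-[3-(4-methoxybenzyloxy)prop-1-en-2-yl]-7,11-dimethyl-7,10-bis(triethylsilyloxy)dodeca-1,8,11-trien-5-yl (2Z)-2-methylbut-2-enoate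
Product: 27 (3R,4S,5R,7R,8E,10R)-3,10-dihydroxy-4-[3-(4-methoxybenzyloxy)prop-1-en-2-yl]-7,11-dimethyl-7-(triethylsilyloxy)dodeca-1,8,11-trien-5-yl (2Z)-2-methylbut-2-enoate
Conditions: HF·pyridine, pyridine, THF, 0 °C
Reagents that add atoms: none
Why: Selective desilylation: buffered fluoride should cleave the secondary allylic silyl ether at C3 much faster than the tertiary one at C10, which is kept to shield that oxygen during bridging.

Step 17
Reactants: 27 (3R,4S,5R,7R,8E,10R)-3,10-dihydroxy-4-[3-(4-methoxybenzyloxy)prop-1-en-2-yl]-7,11-dimethyl-7-(triethylsilyloxy)dodeca-1,8,11-trien-5-yl (2Z)-2-methylbut-2-enoate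
Product: 29 eleven-membered 3,6-O-diisopropylsilylene diether (ring Si, O3, C3, C2, C1, C10, C9, C8, C7, C6, O6; 3-isopropenyl, 6-vinyl, 7-[3-(4-methoxybenzyloxy)prop-1-en-2-yl], 8-angeloyloxy, 10-methyl, 10-triethylsilyloxy; 1E; 3R,6R,7R,8R,10R), via silyl triflate 28 (not isolated)
Conditions: iPr2Si(OTf)2, 2,6-lutidine, CH2Cl2 (1 mM, slow addition of 27), −40 to 0 °C
Reagents that add atoms: di(propan-2-yl)silanediyl bis(trifluoromethanesulfonate), CC(C)[Si](OS(=O)(=O)C(F)(F)F)(OS(=O)(=O)C(F)(F)F)C(C)C
Why: Dialkoxysilane (silylene) formation: one secondary alcohol displaces the first triflate (drawn for O3, intermediate 28) and O6 displaces the second intramolecularly under high dilution. Long Si–O bonds and wide Si–O–C angles ease the eleven-membered ring, and the capped C10 oxygen cannot form a smaller ring.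

Step 18
Reactants: 29 eleven-membered 3,6-O-diisopropylsilylene diether
Product: 30 silylene-bridged (1E,4Z)-cyclodeca-1,4-diene (carbocycle C1–C10; O3 and O6 bridged by Si(iPr)2 in a seven-membered 1,3-dioxa-2-silacyclohept-5-ene containing C4=C5; 7-[3-(4-methoxybenzyloxy)prop-1-en-2-yl], 8-angeloyloxy, 10-triethylsilyloxy; 3R,6R,7R,8R,10R)
Conditions: second-generation Grubbs catalyst RuCl2(=CHPh)(H2IMes)(PCy3) (15 mol%), toluene (2 mM), 80 °C, argon sparge
Reagents that add atoms: none
Why: Proposed new method: the ruthenium benzylidene exchanges with the only monosubstituted alkene, the C6 vinyl group, and the resulting alkylidene undergoes [2+2] cycloaddition and cycloreversion with the C3 isopropenyl group held beside it by the O–Si–O bridge, releasing ethene and forming C4=C5. The closest known reaction type is silicon-tethered ring-closing metathesis of acyclic bis(allyloxy)silanes to seven-membered dioxasilepines with Z-trisubstituted alkenes; here the tether is itself part of an eleven-membered ring, so the closure is transannular. The seven-membered 1,3-dioxa-2-silacyclohept-5-ene closes in the usual small-ring mode, and the ten-membered carbocycle closes with it as a contraction of the eleven-membered silacycle across the new bond. No stereocentre is formed; the new stereo element is the alkene, which must be Z because a seven-membered ring cannot hold an E-alkene. Site selectivity is needed against the E-C1=C2 alkene (flanked by the quaternary C10 and the silyloxy C3), the 1,1-disubstituted C11=C13 alkene (closure with C5 would give a four-membered ring) and the angelate, all too hindered or too electron-poor to compete. High dilution and removal of ethene counter oligomerisation and the reverse reaction.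

Step 19
Reactants: 30 silylene-bridged (1E,4Z)-cyclodeca-1,4-diene
Product: 31 primary C12 alcohol (30 with the 4-methoxybenzyl group removed; 3R,6R,7R,8R,10R)
Conditions: DDQ, CH2Cl2/pH 7 buffer, 0 °C
Reagents that add atoms: none
Why: Oxidative PMB cleavage: electron transfer from the electron-rich benzyl ether and hydrolysis of the oxocarbenium ion free the C12 alcohol; silylene, silyl ether and angelate should tolerate buffered DDQ.

Step 20
Reactants: 31 primary C12 alcohol
Product: 32 C12 enal (2-substituted acrolein on C7; 3R,6R,7R,8R,10R)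
Conditions: Dess–Martin periodinane, NaHCO3, CH2Cl2, 0 °C
Reagents that add atoms: none
Why: Dess–Martin oxidation of the primary allylic alcohol; O3 and O6 are still covered by the silylene, so the doubly allylic carbinol cannot be oxidised.

Step 21
Reactants: 32 C12 enal
Product: 33 C12 acrylic acid (3R,6R,7R,8R,10R)
Conditions: NaClO2, NaH2PO4, 2-methylbut-2-ene, tBuOH/H2O, 0 °C to rt
Reagents that add atoms: sodium chlorite, [Na+].[O-]Cl=O
Why: Pinnick oxidation: chlorous acid converts the enal into the acid, and the alkene scavenger removes hypochlorous acid before it can attack the diene.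

Step 22
Reactants: 33 C12 acrylic acid
Product: 35 target, (3R,6R,7R,8R,10R,1E,4Z)-8-angeloyloxy-3,10-dihydroxygermacra-1,4,11(13)-trien-12,6-olide, via seco acid 34 (not isolated)
Conditions: HF·pyridine, pyridine, THF, 0 °C to rt
Reagents that add atoms: none
Why: Fluoride cleaves the silylene and the tertiary silyl ether (strong Si–F bonds). The freed C6 hydroxyl is γ to the acid and should close the five-membered α-methylene lactone under the mildly acidic conditions; no stereocentre is touched.

## Compound list

1 | (R)-citramalic acid, (2R)-2-hydroxy-2-methylbutanedioic acid | OC(=O)[C@](C)(O)CC(=O)O | starting material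
2 | dimethyl (2R)-2-hydroxy-2-methylbutanedioate | COC(=O)[C@](C)(O)CC(=O)OC | intermediate
3 | methyl (3R)-3,4-dihydroxy-3-methylbutanoate | OC[C@](C)(O)CC(=O)OC | intermediate
4 | methyl (3R)-3-methyl-3,4-bis(triethylsilyloxy)butanoate | CC[Si](CC)(CC)OC[C@](C)(O[Si](CC)(CC)CC)CC(=O)OC | intermediate
5 | methyl (3R)-3-methyl-4-oxo-3-(triethylsilyloxy)butanoate | O=C[C@](C)(O[Si](CC)(CC)CC)CC(=O)OC | intermediate
6 | methyl (3R)-3-methyl-3-(triethylsilyloxy)pent-4-ynoate | C#C[C@](C)(O[Si](CC)(CC)CC)CC(=O)OC | intermediate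
7 | methacrolein, 2-methylprop-2-enal | C=C(C)C=O | starting material
8 | methyl (3R,4E)-5-(dicyclohexylboranyl)-3-methyl-3-(triethylsilyloxy)pent-4-enoate | C1CCCCC1B(C1CCCCC1)/C=C/[C@](C)(O[Si](CC)(CC)CC)CC(=O)OC | intermediate
9 | methyl (3R,4E)-3-methyl-5-(methylzincio)-3-(triethylsilyloxy)pent-4-enoate | C[Zn]/C=C/[C@](C)(O[Si](CC)(CC)CC)CC(=O)OC | intermediate
10 | methyl (3R,4E,6R)-6-hydroxy-3,7-dimethyl-3-(triethylsilyloxy)octa-4,7-dienoate | C=C(C)[C@H](O)/C=C/[C@](C)(O[Si](CC)(CC)CC)CC(=O)OC | intermediate
11 | methyl (3R,4E,6R)-3,7-dimethyl-3,6-bis(triethylsilyloxy)octa-4,7-dienoate | C=C(C)[C@H](O[Si](CC)(CC)CC)/C=C/[C@](C)(O[Si](CC)(CC)CC)CC(=O)OC | intermediate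
12 | (3R,4E,6R)-3,7-dimethyl-3,6-bis(triethylsilyloxy)octa-4,7-dienal | C=C(C)[C@H](O[Si](CC)(CC)CC)/C=C/[C@](C)(O[Si](CC)(CC)CC)CC=O | intermediate
13 | 3-bromo-2-(bromomethyl)prop-1-ene | C=C(CBr)CBr | starting material
14 | 4-methoxybenzyl alcohol | COc1ccc(CO)cc1 | starting material
15 | 1-({[2-(bromomethyl)prop-2-en-1-yl]oxy}methyl)-4-methoxybenzene | C=C(CBr)COCc1ccc(OC)cc1 | intermediate
16 | bromo{2-[(4-methoxybenzyloxy)methyl]prop-2-en-1-yl}zinc | Br[Zn]CC(=C)COCc1ccc(OC)cc1 | intermediate
17 | (4RS,6R,7E,9R)-1-(4-methoxybenzyloxy)-6,10-dimethyl-2-methylidene-6,9-bis(triethylsilyloxy)undeca-7,10-dien-4-ol | C=C(C)[C@H](O[Si](CC)(CC)CC)/C=C/[C@](C)(O[Si](CC)(CC)CC)CC(O)CC(=C)COCc1ccc(OC)cc1 | intermediate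
18 | (6R,7E,9R)-1-(4-methoxybenzyloxy)-6,10-dimethyl-2-methylidene-6,9-bis(triethylsilyloxy)undeca-7,10-dien-4-one | C=C(C)[C@H](O[Si](CC)(CC)CC)/C=C/[C@](C)(O[Si](CC)(CC)CC)CC(=O)CC(=C)COCc1ccc(OC)cc1 | intermediate
19 | acrolein, prop-2-enal | C=CC=O | starting material
20 | (Z)-enol diisopinocampheylborinate of 18, enolised towards C7 | C=C(C)[C@H](O[Si](CC)(CC)CC)/C=C/[C@](C)(O[Si](CC)(CC)CC)C/C(=C/C(=C)COCc1ccc(OC)cc1)OB([C@@H]1C[C@@H]2C[C@@H](C2(C)C)[C@H]1C)[C@@H]1C[C@@H]2C[C@@H](C2(C)C)[C@H]1C | intermediate
21 | (3R,4S,7R,8E,10R)-3-hydroxy-4-[3-(4-methoxybenzyloxy)prop-1-en-2-yl]-7,11-dimethyl-7,10-bis(triethylsilyloxy)dodeca-1,8,11-trien-5-one | C=C[C@@H](O)[C@H](C(=C)COCc1ccc(OC)cc1)C(=O)C[C@@](C)(O[Si](CC)(CC)CC)/C=C/[C@@H](O[Si](CC)(CC)CC)C(C)=C | intermediate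
22 | (3R,4R,5R,7R,8E,10R)-5-hydroxy-4-[3-(4-methoxybenzyloxy)prop-1-en-2-yl]-7,11-dimethyl-7,10-bis(triethylsilyloxy)dodeca-1,8,11-trien-3-yl acetate | C=C[C@@H](OC(C)=O)[C@H](C(=C)COCc1ccc(OC)cc1)[C@H](O)C[C@@](C)(O[Si](CC)(CC)CC)/C=C/[C@@H](O[Si](CC)(CC)CC)C(C)=C | intermediate
23 | angelic acid, (2Z)-2-methylbut-2-enoic acid | C/C=C(/C)C(=O)O | starting material
24 | (2Z)-2-methylbut-2-enoic 2,4,6-trichlorobenzoic anhydride | C/C=C(/C)C(=O)OC(=O)c1c(Cl)cc(Cl)cc1Cl | intermediate
25 | (3R,4R,5R,7R,8E,10R)-3-acetoxy-4-[3-(4-methoxybenzyloxy)prop-1-en-2-yl]-7,11-dimethyl-7,10-bis(triethylsilyloxy)dodeca-1,8,11-trien-5-yl (2Z)-2-methylbut-2-enoate | C=C[C@@H](OC(C)=O)[C@H](C(=C)COCc1ccc(OC)cc1)[C@H](OC(=O)/C(C)=C\C)C[C@@](C)(O[Si](CC)(CC)CC)/C=C/[C@@H](O[Si](CC)(CC)CC)C(C)=C | intermediate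
26 | (3R,4S,5R,7R,8E,10R)-3-hydroxy-4-[3-(4-methoxybenzyloxy)prop-1-en-2-yl]-7,11-dimethyl-7,10-bis(triethylsilyloxy)dodeca-1,8,11-trien-5-yl (2Z)-2-methylbut-2-enoate | C=C[C@@H](O)[C@H](C(=C)COCc1ccc(OC)cc1)[C@H](OC(=O)/C(C)=C\C)C[C@@](C)(O[Si](CC)(CC)CC)/C=C/[C@@H](O[Si](CC)(CC)CC)C(C)=C | intermediate
27 | (3R,4S,5R,7R,8E,10R)-3,10-dihydroxy-4-[3-(4-methoxybenzyloxy)prop-1-en-2-yl]-7,11-dimethyl-7-(triethylsilyloxy)dodeca-1,8,11-trien-5-yl (2Z)-2-methylbut-2-enoate | C=C[C@@H](O)[C@H](C(=C)COCc1ccc(OC)cc1)[C@H](OC(=O)/C(C)=C\C)C[C@@](C)(O[Si](CC)(CC)CC)/C=C/[C@@H](O)C(C)=C | intermediate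
28 | 27 with its dodecatriene 10-hydroxyl (target O3) converted into the di(propan-2-yl)(trifluoromethanesulfonyloxy)silyl ether | C=C[C@@H](O)[C@H](C(=C)COCc1ccc(OC)cc1)[C@H](OC(=O)/C(C)=C\C)C[C@@](C)(O[Si](CC)(CC)CC)/C=C/[C@@H](O[Si](C(C)C)(C(C)C)OS(=O)(=O)C(F)(F)F)C(C)=C | intermediate
29 | eleven-membered 3,6-O-diisopropylsilylene diether (3-isopropenyl, 6-vinyl, 7-[3-(4-methoxybenzyloxy)prop-1-en-2-yl], 8-angeloyloxy, 10-methyl, 10-triethylsilyloxy; 1E; 3R,6R,7R,8R,10R) | C=C[C@H]1O[Si](C(C)C)(C(C)C)O[C@@H](C(C)=C)/C=C/[C@](C)(O[Si](CC)(CC)CC)C[C@@H](OC(=O)/C(C)=C\C)[C@H]1C(=C)COCc2ccc(OC)cc2 | intermediate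
30 | 3,6-O-diisopropylsilylene-bridged (1E,4Z)-cyclodeca-1,4-diene with 7-[3-(4-methoxybenzyloxy)prop-1-en-2-yl], 8-angeloyloxy, 10-triethylsilyloxy (3R,6R,7R,8R,10R) | C=C(COCc4ccc(OC)cc4)[C@H]1[C@@H]2O[Si](C(C)C)(C(C)C)O[C@H](/C=C/[C@](C)(O[Si](CC)(CC)CC)C[C@H]1OC(=O)/C(C)=C\C)/C(C)=C\2 | intermediate
31 | C12 alcohol: 30 with 7-(3-hydroxyprop-1-en-2-yl) (3R,6R,7R,8R,10R) | C=C(CO)[C@H]1[C@@H]2O[Si](C(C)C)(C(C)C)O[C@H](/C=C/[C@](C)(O[Si](CC)(CC)CC)C[C@H]1OC(=O)/C(C)=C\C)/C(C)=C\2 | intermediate
32 | C12 enal: 30 with 7-(3-oxoprop-1-en-2-yl) (3R,6R,7R,8R,10R) | C=C(C=O)[C@H]1[C@@H]2O[Si](C(C)C)(C(C)C)O[C@H](/C=C/[C@](C)(O[Si](CC)(CC)CC)C[C@H]1OC(=O)/C(C)=C\C)/C(C)=C\2 | intermediate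
33 | C12 acid: 30 with 7-(1-carboxyethenyl) (3R,6R,7R,8R,10R) | C=C(C(=O)O)[C@H]1[C@@H]2O[Si](C(C)C)(C(C)C)O[C@H](/C=C/[C@](C)(O[Si](CC)(CC)CC)C[C@H]1OC(=O)/C(C)=C\C)/C(C)=C\2 | intermediate
34 | seco acid: 2-[(1E,4Z)-8-angeloyloxy-3,6,10-trihydroxy-4,10-dimethylcyclodeca-1,4-dien-7-yl]prop-2-enoic acid (target locants; 3R,6R,7S,8R,10R) | C=C(C(=O)O)[C@H]1[C@H](O)/C=C(/C)[C@H](O)/C=C/[C@](C)(O)C[C@H]1OC(=O)/C(C)=C\C | intermediate
35 | (3R,6R,7R,8R,10R,1E,4Z)-8-angeloyloxy-3,10-dihydroxygermacra-1,4,11(13)-trien-12,6-olide | C=C1C(=O)O[C@@H]2/C=C(/C)[C@H](O)/C=C/[C@](C)(O)C[C@@H](OC(=O)/C(C)=C\C)[C@@H]12 | target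

## Step count and least certain steps

Total: 22 steps. Longest linear sequence: 21 steps (1–8 and 10–22) from 1; step 9 is a one-step side branch.

**Step 18 (key step).** The most likely failure is that the ruthenium alkylidene formed at the vinyl group does not engage the hindered isopropenyl group inside the eleven-membered ring. It would then turn to intermolecular metathesis, or the strained bridged diene would re-open under ethene.

Fallback with known chemistry, setting out from 5 and returning at 30: the ring is closed by an intramolecular Nozaki–Hiyama–Kishi reaction at C2–C3 and the Z-alkene is brought in ready-made.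
- Takai iodo-olefination of 5 (CrCl2, CHI3) gives the E-alkenyl iodide methyl (3R,4E)-5-iodo-3-methyl-3-(triethylsilyloxy)pent-4-enoate F1.
- Reduction as in step 8 gives the aldehyde (3R,4E)-5-iodo-3-methyl-3-(triethylsilyloxy)pent-4-enal F2.
- Allylation with 15 as in step 10 gives the homoallylic alcohol F3, and oxidation as in step 11 the β,γ-unsaturated ketone F4.
- The aldol of step 12, run with (Z)-3-methyl-4-(triethylsilyloxy)but-2-enal in place of 19, gives the syn-aldol adduct F5, which already holds Z-C4=C5.
- Evans–Tishchenko reduction gives the 6-acetate F6, and Yamaguchi esterification with 23 the angelate F7.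
- Swern oxidation turns the primary silyl ether directly into the Z-enal F8.
- CrCl2 with catalytic NiCl2 in DMSO at high dilution adds the alkenyl iodide to the aldehyde and closes the ring to the cyclodecadienol F9 (C3 epimers possible).
- Methanolysis of the acetate gives the 3,6-diol F10. The bridging of step 17, now a seven-membered closure open only to the 3,6-syn epimer, gives 30.

**Step 17.** Intermolecular silylation to oligomers is the likely failure, because an eleven-membered closure is entropically and transannularly disfavoured. Fallback from 27, returning at 29: the bridge is built in two stages through an isolable hydrosilane. iPr2Si(H)Cl and imidazole give the 3-O-diisopropylsilyl ether F11. Its Si–H bond is converted with N-bromosuccinimide at 0 °C into the bromosilane, which is added slowly to 2,6-lutidine and DMAP so that O6 closes the ring at very low stationary concentration.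

**Step 12.** Facial discrimination may be poor, because the isopinocampheyl ligands must differentiate an enolate with a branched α-alkenyl group. The β,γ-alkene may also migrate into conjugation before enolisation. Fallback from 18, returning at 21 and at 18: reagent control is given up. Bu2BOTf/iPr2NEt still gives only the two 6,7-syn adducts through the Z-enolborinate. These are diastereomers because of C3 and C10 and are separated. The unwanted (6S,7R) syn adduct F12 is cleaved back to 18 by base-induced retro-aldol reaction and recycled.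

**Step 15.** The angelate may migrate from O8 to the freed O6 alkoxide (1,3-acyl shift), or be lost by methanolysis. Fallback from 21, returning at 27: no acetate is used.
- O6 is silylated (Et3SiCl, imidazole) to the 6-O-triethylsilyl ketone F13.
- The ketone is reduced under reagent control by Corey–Bakshi–Shibata reduction ((S)-methyl-oxazaborolidine, BH3·SMe2; branched C7 as the large group) to the 8R alcohol F14.
- Yamaguchi esterification with 23 gives the angelate F15.
- One buffered HF·pyridine treatment removes both secondary silyl ethers and gives 27.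

## Further compounds

F1 | step 18 | methyl (3R,4E)-5-iodo-3-methyl-3-(triethylsilyloxy)pent-4-enoate | I/C=C/[C@](C)(O[Si](CC)(CC)CC)CC(=O)OC
F2 | step 18 | (3R,4E)-5-iodo-3-methyl-3-(triethylsilyloxy)pent-4-enal | I/C=C/[C@](C)(O[Si](CC)(CC)CC)CC=O
F3 | step 18 | (4RS,6R,7E)-8-iodo-1-(4-methoxybenzyloxy)-6-methyl-2-methylidene-6-(triethylsilyloxy)oct-7-en-4-ol | I/C=C/[C@](C)(O[Si](CC)(CC)CC)CC(O)CC(=C)COCc1ccc(OC)cc1
F4 | step 18 | (6R,7E)-8-iodo-1-(4-methoxybenzyloxy)-6-methyl-2-methylidene-6-(triethylsilyloxy)oct-7-en-4-one | I/C=C/[C@](C)(O[Si](CC)(CC)CC)CC(=O)CC(=C)COCc1ccc(OC)cc1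
F5 | step 18 | syn-aldol adduct (target locants 6R,7S,10R; Z-C4=C5, C3H2 triethylsilyl ether, E-alkenyl iodide at C1=C2, ketone at C8) | CC[Si](CC)(CC)OC/C(C)=C\[C@@H](O)[C@H](C(=C)COCc1ccc(OC)cc1)C(=O)C[C@@](C)(O[Si](CC)(CC)CC)/C=C/I
F6 | step 18 | 6-acetate with free 8R hydroxyl derived from F5 (6R,7R,8R,10R) | CC[Si](CC)(CC)OC/C(C)=C\[C@@H](OC(C)=O)[C@H](C(=C)COCc1ccc(OC)cc1)[C@H](O)C[C@@](C)(O[Si](CC)(CC)CC)/C=C/I
F7 | step 18 | 8-angelate of F6 | CC[Si](CC)(CC)OC/C(C)=C\[C@@H](OC(C)=O)[C@H](C(=C)COCc1ccc(OC)cc1)[C@H](OC(=O)/C(C)=C\C)C[C@@](C)(O[Si](CC)(CC)CC)/C=C/I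
F8 | step 18 | Z-enal (C3 aldehyde) derived from F7 | O=C/C(C)=C\[C@@H](OC(C)=O)[C@H](C(=C)COCc1ccc(OC)cc1)[C@H](OC(=O)/C(C)=C\C)C[C@@](C)(O[Si](CC)(CC)CC)/C=C/I
F9 | step 18 | (1E,4Z)-cyclodeca-1,4-dien-3-ol with 6-acetoxy, 7-[3-(4-methoxybenzyloxy)prop-1-en-2-yl], 8-angeloyloxy, 10-triethylsilyloxy (3R epimer drawn) | C=C(COCc1ccc(OC)cc1)[C@H]1[C@H](OC(C)=O)/C=C(/C)[C@H](O)/C=C/[C@](C)(O[Si](CC)(CC)CC)C[C@H]1OC(=O)/C(C)=C\C
F10 | step 18 | 3,6-diol obtained from F9 by deacetylation | C=C(COCc1ccc(OC)cc1)[C@H]1[C@H](O)/C=C(/C)[C@H](O)/C=C/[C@](C)(O[Si](CC)(CC)CC)C[C@H]1OC(=O)/C(C)=C\C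
F11 | step 17 | 3-O-[di(propan-2-yl)silyl] ether of 27 (Si–H) | C=C[C@@H](O)[C@H](C(=C)COCc1ccc(OC)cc1)[C@H](OC(=O)/C(C)=C\C)C[C@@](C)(O[Si](CC)(CC)CC)/C=C/[C@@H](O[SiH](C(C)C)C(C)C)C(C)=C
F12 | step 12 | (6S,7R) syn-aldol diastereomer of 21 | C=C[C@H](O)[C@@H](C(=C)COCc1ccc(OC)cc1)C(=O)C[C@@](C)(O[Si](CC)(CC)CC)/C=C/[C@@H](O[Si](CC)(CC)CC)C(C)=C
F13 | step 15 | 6-O-triethylsilyl ether of 21 | C=C[C@@H](O[Si](CC)(CC)CC)[C@H](C(=C)COCc1ccc(OC)cc1)C(=O)C[C@@](C)(O[Si](CC)(CC)CC)/C=C/[C@@H](O[Si](CC)(CC)CC)C(C)=C
F14 | step 15 | 8R alcohol from reduction of F13 | C=C[C@@H](O[Si](CC)(CC)CC)[C@H](C(=C)COCc1ccc(OC)cc1)[C@H](O)C[C@@](C)(O[Si](CC)(CC)CC)/C=C/[C@@H](O[Si](CC)(CC)CC)C(C)=C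
F15 | step 15 | 8-angelate of F14 | C=C[C@@H](O[Si](CC)(CC)CC)[C@H](C(=C)COCc1ccc(OC)cc1)[C@H](OC(=O)/C(C)=C\C)C[C@@](C)(O[Si](CC)(CC)CC)/C=C/[C@@H](O[Si](CC)(CC)CC)C(C)=C
A1 | alternative 1 | open-chain C8 aldoxime with 3-O-TBS, lactone and terminal 1,3-diene | C=C1C(=O)O[C@H](/C=C(/C)[C@H](O[Si](C)(C)C(C)(C)C)/C=C/C(C)=C)[C@H]1C=NO
A2 | alternative 1 | isoxazoline-bridged ten-membered lactone | C=C1C(=O)O[C@@H]2/C=C(/C)[C@H](O[Si](C)(C)C(C)(C)C)/C=C/[C@]3(C)ON=C(C3)[C@@H]12
A3 | alternative 2 | open-chain Z-alkenyl iodide / E-alkenylstannane lactone | C=C1C(=O)O[C@H](/C=C(/C)I)[C@H]1[C@H](OC(=O)/C(C)=C\C)C[C@@](C)(O)/C=C/[Sn](CCCC)(CCCC)CCCC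
A4 | alternative 2 | 3-oxo macrocycle (cross-conjugated dienone) | C=C1C(=O)O[C@@H]2/C=C(/C)C(=O)/C=C/[C@](C)(O)C[C@@H](OC(=O)/C(C)=C\C)[C@@H]12
A5 | alternative 3 | trans-decalin with C6 tertiary alcohol and equatorial C2 mesylate | C=C(CO[Si](CC)(CC)CC)[C@H]1[C@]2(O)C=C(C)[C@H](O[Si](C)(C)C(C)(C)C)[C@H](OS(C)(=O)=O)[C@H]2[C@](C)(O[Si](C)(C)C(C)(C)C)C[C@H]1OCc3ccc(OC)cc3
A6 | alternative 3 | (1E,4Z)-cyclodecadien-6-one with protected C3, C8, C10 and C12 oxygens | C=C(CO[Si](CC)(CC)CC)[C@H]1C(=O)/C=C(/C)[C@H](O[Si](C)(C)C(C)(C)C)/C=C/[C@](C)(O[Si](C)(C)C(C)(C)C)C[C@H]1OCc2ccc(OC)cc2
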